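**Retrosynthetic overview**

1. Germacrane numbering is used: C1 carbinol, C4–C5 oxirane, C6 angelate carbinol, C7/C8 lactone ring fusion, C12 lactone carbonyl, exocyclic C10=C14 and C11=C13. The last operations are angeloylation of the C6 hydroxyl and removal of a C1 silyl ether.
2. Key disconnection C6–C7: the ten-membered carbocycle is closed by a CrCl2-mediated intramolecular allylation of a C6 α,β-epoxy aldehyde by a (5S)-3-(bromomethyl)butenolide. This one operation closes the medium ring, sets C6 and C7, moves the butenolide alkene out to C11=C13 and frees the C6 hydroxyl.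
3. Enabling feature: C6(O)–C7–C11(=C13) is a homoallylic alcohol whose ring-fusion carbon C7 is the γ-carbon of an allyl unit built into the γ-lactone ring. The C5/C6 (Felkin–Anh, anti), C6/C7 (chair, anti) and C7/C8 (trans across the lactone) relationships of the target are all the intrinsically favoured ones.
4. Open-chain precursor: the butenolide ring comes from ring-closing metathesis of a C8 2-(bromomethyl)acrylate; the C1–C10 bond from a Ni/Cr alkenyl–aldehyde coupling followed by CBS reduction (C1). The two pieces are an epoxy aldehyde from nerol (Sharpless epoxidation sets C4 and C5) and (S)-5-bromohexa-1,5-dien-3-yl acetate (acrolein plus 2,3-dibromopropene, Sharpless kinetic resolution sets C8).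
5. Ring order: oxirane (step 1), butenolide (step 13), ten-membered carbocycle (step 16).

Key step: step 16

Remark: C7 changes its CIP descriptor (S in the free C6 alcohol, R in the C6 esters) only through the ranking rules; the geometry is the same throughout.

**Route**

Step 1
Reactants: 1 nerol
Product: 2 (2S,3R)-2,3-epoxynerol
Conditions: Ti(OiPr)4 (10 mol%), L-(+)-diethyl tartrate (12 mol%), t-BuOOH, 4 Å MS, CH2Cl2, −20 °C
Reagents that add atoms: tert-butyl hydroperoxide, CC(C)(C)OO
Why: Sharpless asymmetric epoxidation of the Z-allylic alcohol, in which L-(+)-tartrate should deliver oxygen to the face that gives the (2S,3R)-oxirane (C5 and C4 of the target), the cis relationship of CH2OH and chain follows from the Z-alkene, and the isolated trisubstituted alkene is not touched.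

Step 2
Reactants: 2 (2S,3R)-2,3-epoxynerol
Product: 3 (2R,3S)-3-{[(4-methoxybenzyl)oxy]methyl}-2-methyl-2-(4-methylpent-3-en-1-yl)oxirane
Conditions: NaH, 4-methoxybenzyl chloride, Bu4NI (cat.), THF/DMF, 0 °C to rt
Reagents that add atoms: 4-methoxybenzyl chloride, COc1ccc(CCl)cc1
Why: Williamson etherification of the primary alkoxide, which in an aprotic medium should be faster than Payne rearrangement, so the oxirane stereocentres are untouched.

Step 3
Reactants: 3 (2R,3S)-3-{[(4-methoxybenzyl)oxy]methyl}-2-methyl-2-(4-methylpent-3-en-1-yl)oxirane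
Product: 4 3-[(2R,3S)-3-{[(4-methoxybenzyl)oxy]methyl}-2-methyloxiran-2-yl]propanal
Conditions: OsO4 (2 mol%), NaIO4, 2,6-lutidine, dioxane/H2O, rt
Reagents that add atoms: sodium periodate (oxygen source through the OsO4 cycle), [Na+].[O-]I(=O)(=O)=O
Why: Lemieux–Johnson cleavage of the only remaining alkene (dihydroxylation, then glycol cleavage to the aldehyde and acetone), with 2,6-lutidine keeping the medium near neutral for the oxirane and the PMB ether.

Step 4
Reactants: 5 acrolein; 6 2,3-dibromopropene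
Product: 7 (±)-5-bromohexa-1,5-dien-3-ol
Conditions: indium powder, THF/H2O (1:1), rt
Reagents that add atoms: none
Why: Barbier-type indium-mediated 2-bromoallylation in water, in which the allylindium adds 1,2 to the enal and the vinylic C–Br bond is not reduced; the carbinol is formed racemic.

Step 5
Reactants: 7 (±)-5-bromohexa-1,5-dien-3-ol
Product: 8 (3S)-5-bromohexa-1,5-dien-3-ol
Conditions: Ti(OiPr)4 (1.0 equiv), D-(−)-diisopropyl tartrate (1.2 equiv), t-BuOOH (0.6 equiv), 4 Å MS, CH2Cl2, −20 °C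
Reagents that add atoms: none
Why: Sharpless kinetic resolution of a secondary allylic alcohol, in which D-(−)-tartrate should epoxidize the vinyl group of the (R)-enantiomer much faster (erythro epoxy alcohol), leaving the (S)-alcohol (C8 of the target) once slightly more than half has reacted; the 2-bromoalkene is not an allylic-alcohol alkene and stays.

Step 6
Reactants: 8 (3S)-5-bromohexa-1,5-dien-3-ol
Product: 9 (3S)-5-bromohexa-1,5-dien-3-yl acetate
Conditions: Ac2O, pyridine, DMAP (cat.), CH2Cl2, 0 °C to rt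
Reagents that add atoms: acetic anhydride, CC(=O)OC(C)=O
Why: Standard O-acetylation; the acetate tolerates the chromium chemistry of step 7 and can later be removed beside a silyl ether.

Step 7
Reactants: 9 (3S)-5-bromohexa-1,5-dien-3-yl acetate; 4 3-[(2R,3S)-3-{[(4-methoxybenzyl)oxy]methyl}-2-methyloxiran-2-yl]propanal
Product: 11 (3S,6RS)-6-hydroxy-8-[(2R,3S)-3-{[(4-methoxybenzyl)oxy]methyl}-2-methyloxiran-2-yl]-5-methylideneoct-1-en-3-yl acetate, via alkenylchromium dichloride 10 (not isolated)
Conditions: CrCl2 (4 equiv), NiCl2 (2 mol%), DMF, rt; aq. NH4Cl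
Reagents that add atoms: none
Why: Nozaki–Hiyama–Kishi alkenylation, in which zerovalent nickel inserts into the vinylic C–Br bond and transmetalation gives the alkenylchromium 10 (trivalent chromium) that adds only to the aldehyde and spares acetate, oxirane and PMB ether; the new carbinol is not controlled and is erased in step 8.

Step 8
Reactants: 11 (3S,6RS)-6-hydroxy-8-[(2R,3S)-3-{[(4-methoxybenzyl)oxy]methyl}-2-methyloxiran-2-yl]-5-methylideneoct-1-en-3-yl acetate
Product: 12 (3S)-8-[(2R,3S)-3-{[(4-methoxybenzyl)oxy]methyl}-2-methyloxiran-2-yl]-5-methylidene-6-oxooct-1-en-3-yl acetate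
Conditions: Dess–Martin periodinane, NaHCO3, CH2Cl2, 0 °C to rt
Reagents that add atoms: none
Why: Buffered Dess–Martin oxidation of the secondary allylic alcohol, which converges both epimers into one enone.

Step 9
Reactants: 12 (3S)-8-[(2R,3S)-3-{[(4-methoxybenzyl)oxy]methyl}-2-methyloxiran-2-yl]-5-methylidene-6-oxooct-1-en-3-yl acetate
Product: 13 (3S,6S)-6-hydroxy-8-[(2R,3S)-3-{[(4-methoxybenzyl)oxy]methyl}-2-methyloxiran-2-yl]-5-methylideneoct-1-en-3-yl acetate
Conditions: (R)-2-methyl-CBS-oxazaborolidine (0.5 equiv), catecholborane, toluene, −78 °C; MeOH, aq. NaHCO3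
Reagents that add atoms: none
Why: Corey–Bakshi–Shibata reduction, in which the α-branched alkenyl group is the large and the CH2CH2 chain the small ketone substituent, so the (R)-catalyst should deliver hydride to the face that gives the (S)-carbinol (C1 of the target) by 1,2-reduction.

Step 10
Reactants: 13 (3S,6S)-6-hydroxy-8-[(2R,3S)-3-{[(4-methoxybenzyl)oxy]methyl}-2-methyloxiran-2-yl]-5-methylideneoct-1-en-3-yl acetate
Product: 14 (3S,6S)-8-[(2R,3S)-3-{[(4-methoxybenzyl)oxy]methyl}-2-methyloxiran-2-yl]-5-methylidene-6-[(triethylsilyl)oxy]oct-1-en-3-yl acetate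
Conditions: Et3SiCl, imidazole, CH2Cl2, 0 °C
Reagents that add atoms: chlorotriethylsilane, CC[Si](Cl)(CC)CC
Why: Silylation of the secondary allylic alcohol under mild base, done without delay so that the free hydroxyl cannot open the oxirane in a 5-exo fashion.

Step 11
Reactants: 14 (3S,6S)-8-[(2R,3S)-3-{[(4-methoxybenzyl)oxy]methyl}-2-methyloxiran-2-yl]-5-methylidene-6-[(triethylsilyl)oxy]oct-1-en-3-yl acetate
Product: 15 (3S,6S)-8-[(2R,3S)-3-{[(4-methoxybenzyl)oxy]methyl}-2-methyloxiran-2-yl]-5-methylidene-6-[(triethylsilyl)oxy]oct-1-en-3-ol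
Conditions: K2CO3 (cat.), MeOH, 0 °C
Reagents that add atoms: none
Why: Base-catalysed transesterification removes the acetate, while the TES ether, the oxirane and the PMB ether are stable to K2CO3 in cold methanol.

Step 12
Reactants: 15 (3S,6S)-8-[(2R,3S)-3-{[(4-methoxybenzyl)oxy]methyl}-2-methyloxiran-2-yl]-5-methylidene-6-[(triethylsilyl)oxy]oct-1-en-3-ol; 16 2-(bromomethyl)prop-2-enoic acid
Product: 17 (3S,6S)-8-[(2R,3S)-3-{[(4-methoxybenzyl)oxy]methyl}-2-methyloxiran-2-yl]-5-methylidene-6-[(triethylsilyl)oxy]oct-1-en-3-yl 2-(bromomethyl)prop-2-enoate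
Conditions: DCC, DMAP (5 mol%), CH2Cl2, −20 to 0 °C
Reagents that add atoms: none
Why: Steglich esterification of the secondary allylic alcohol, with low temperature and only catalytic DMAP so that the allylic bromide is not displaced.

Step 13
Reactants: 17 (3S,6S)-8-[(2R,3S)-3-{[(4-methoxybenzyl)oxy]methyl}-2-methyloxiran-2-yl]-5-methylidene-6-[(triethylsilyl)oxy]oct-1-en-3-yl 2-(bromomethyl)prop-2-enoate
Product: 18 (5S)-3-(bromomethyl)-5-{(3S)-5-[(2R,3S)-3-{[(4-methoxybenzyl)oxy]methyl}-2-methyloxiran-2-yl]-2-methylidene-3-[(triethylsilyl)oxy]pentyl}furan-2(5H)-one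
Conditions: second-generation Hoveyda–Grubbs catalyst (10 mol%), toluene (5 mM), 80 °C
Reagents that add atoms: none
Why: Ring-closing metathesis, in which the ruthenium alkylidene forms at the monosubstituted vinyl group and closes onto the acrylate alkene to the five-membered trisubstituted butenolide (the C10 methylidene could only give a four-membered ring or a tetrasubstituted alkene), the phosphine-free catalyst spares the allylic bromide and C8 is untouched.

Step 14
Reactants: 18 (5S)-3-(bromomethyl)-5-{(3S)-5-[(2R,3S)-3-{[(4-methoxybenzyl)oxy]methyl}-2-methyloxiran-2-yl]-2-methylidene-3-[(triethylsilyl)oxy]pentyl}furan-2(5H)-one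
Product: 19 (5S)-3-(bromomethyl)-5-{(3S)-5-[(2R,3S)-3-(hydroxymethyl)-2-methyloxiran-2-yl]-2-methylidene-3-[(triethylsilyl)oxy]pentyl}furan-2(5H)-one
Conditions: DDQ, CH2Cl2/pH 7 phosphate buffer (10:1), 0 °C
Reagents that add atoms: none
Why: Oxidative PMB cleavage by DDQ (hydride abstraction, hydrolysis of the oxocarbenium ion) under neutral buffered conditions that leave the allylic bromide, the oxirane and the TES ether intact.

Step 15
Reactants: 19 (5S)-3-(bromomethyl)-5-{(3S)-5-[(2R,3S)-3-(hydroxymethyl)-2-methyloxiran-2-yl]-2-methylidene-3-[(triethylsilyl)oxy]pentyl}furan-2(5H)-one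
Product: 20 (2R,3R)-3-{(3S)-5-[(2S)-4-(bromomethyl)-5-oxo-2,5-dihydrofuran-2-yl]-4-methylidene-3-[(triethylsilyl)oxy]pentyl}-3-methyloxirane-2-carbaldehyde
Conditions: Dess–Martin periodinane, NaHCO3, CH2Cl2, 0 °C; used at once
Reagents that add atoms: none
Why: Dess–Martin oxidation of the primary epoxy alcohol to the α,β-epoxy aldehyde without amine base, so that neither the acidic C8 proton of the butenolide nor the oxirane is put at risk.

Step 16
Reactants: 20 (2R,3R)-3-{(3S)-5-[(2S)-4-(bromomethyl)-5-oxo-2,5-dihydrofuran-2-yl]-4-methylidene-3-[(triethylsilyl)oxy]pentyl}-3-methyloxirane-2-carbaldehyde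
Product: 22 (1S,4R,5S,6S,7S,8S)-4,5-epoxy-6-hydroxy-1-[(triethylsilyl)oxy]germacra-10(14),11(13)-dien-12,8-olide, via allylchromium dichloride 21 (not isolated)
Conditions: CrCl2 (10 equiv), THF/DMF (10:1), rt, syringe-pump addition of 20 over 10 h (final 2 mM); aq. NH4Cl
Reagents that add atoms: none
Why: Two equivalents of CrCl2 reduce the allylic C–Br bond to the allylchromium dichloride 21 (trivalent chromium), which adds to the tethered aldehyde through a six-membered chair transition state with allylic transposition (SE2′), so that C7, the γ-carbon of the allyl unit, bonds to C6 and the ring alkene moves out to the exocyclic C11=C13 position. The closest known reaction types are the intramolecular Nozaki–Hiyama (Barbier-type) allylation used to close ten-membered germacranolide carbocycles and the chromium- or indium-mediated addition of 3-(bromomethyl)butenolides to aldehydes. The ten-membered carbocycle is closed by 1,2-addition of the γ-terminus to the aldehyde carbonyl under high dilution; the lactone ring is not opened but converted from butenolide into the α-methylene-γ-butyrolactone. C7 is set by attack on the butenolide face anti to the C8 side chain (trans ring fusion); C6 is set by the chair transition state, in which the ring-fixed E-type allyl geometry and an equatorial aldehyde substituent give the anti homoallylic alcohol, and the same aldehyde face is the Felkin–Anh face of the cis-epoxy aldehyde (C5–O bond anti to the forming bond), so all three controlling elements are matched. The step needs γ- over α-attack of the allyl unit (secured by the cyclic transition state of the primary allylchromium; α-attack would give a twelve-membered ring), aldehyde-only reactivity (the organochromium should not open the oxirane or attack lactone, TES ether or C10 methylidene) and cyclization over oligomerization (slow addition, 2 mM).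

Step 17
Reactants: 22 (1S,4R,5S,6S,7S,8S)-4,5-epoxy-6-hydroxy-1-[(triethylsilyl)oxy]germacra-10(14),11(13)-dien-12,8-olide; 23 angelic acid
Product: 25 (1S,4R,5S,6S,7R,8S)-6-(angeloyloxy)-4,5-epoxy-1-[(triethylsilyl)oxy]germacra-10(14),11(13)-dien-12,8-olide, via angelic 2,4,6-trichlorobenzoic anhydride 24 (not isolated)
Conditions: 23, 2,4,6-trichlorobenzoyl chloride, Et3N, toluene, rt, 2 h; then 22, 80 °C
Reagents that add atoms: none
Why: Greene-type (Yamaguchi) acylation through the mixed anhydride 24 without a nucleophilic catalyst, in which the hindered C6 alcohol attacks the less hindered angeloyl carbonyl and the absence of DMAP should avoid Z to E isomerization to the tiglate.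

Step 18
Reactants: 25 (1S,4R,5S,6S,7R,8S)-6-(angeloyloxy)-4,5-epoxy-1-[(triethylsilyl)oxy]germacra-10(14),11(13)-dien-12,8-olide
Product: 26 (1S,4R,5S,6S,7R,8S)-6-(angeloyloxy)-4,5-epoxy-1-hydroxygermacra-10(14),11(13)-dien-12,8-olide (CNP0104965.1)
Conditions: HF·pyridine, pyridine, THF, 0 °C
Reagents that add atoms: none
Why: Buffered fluoride cleavage of the secondary allylic TES ether, mild enough for the oxirane, the angelate and the α-methylene lactone.

**Compound list**

1 | nerol, (2Z)-3,7-dimethylocta-2,6-dien-1-ol | CC(C)=CCC/C(C)=C\CO | starting material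
2 | (2S,3R)-2,3-epoxynerol, [(2S,3R)-3-methyl-3-(4-methylpent-3-en-1-yl)oxiran-2-yl]methanol | CC(C)=CCC[C@@]1(C)O[C@H]1CO | intermediate
3 | (2R,3S)-3-{[(4-methoxybenzyl)oxy]methyl}-2-methyl-2-(4-methylpent-3-en-1-yl)oxirane | CC(C)=CCC[C@@]1(C)O[C@H]1COCc2ccc(OC)cc2 | intermediate
4 | 3-[(2R,3S)-3-{[(4-methoxybenzyl)oxy]methyl}-2-methyloxiran-2-yl]propanal | O=CCC[C@@]1(C)O[C@H]1COCc2ccc(OC)cc2 | intermediate
5 | acrolein, prop-2-enal | C=CC=O | starting material
6 | 2,3-dibromopropene | C=C(Br)CBr | starting material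
7 | (±)-5-bromohexa-1,5-dien-3-ol | C=CC(O)CC(Br)=C | intermediate
8 | (3S)-5-bromohexa-1,5-dien-3-ol | C=C[C@@H](O)CC(Br)=C | intermediate
9 | (3S)-5-bromohexa-1,5-dien-3-yl acetate | C=C[C@@H](OC(C)=O)CC(Br)=C | intermediate
10 | [(4S)-4-acetoxyhexa-1,5-dien-2-yl]chromium dichloride | C=C[C@@H](OC(C)=O)CC(=C)[Cr](Cl)Cl | intermediate (not isolated)
11 | (3S,6RS)-6-hydroxy-8-[(2R,3S)-3-{[(4-methoxybenzyl)oxy]methyl}-2-methyloxiran-2-yl]-5-methylideneoct-1-en-3-yl acetate | C=C[C@@H](OC(C)=O)CC(=C)C(O)CC[C@@]1(C)O[C@H]1COCc2ccc(OC)cc2 | intermediate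
12 | (3S)-8-[(2R,3S)-3-{[(4-methoxybenzyl)oxy]methyl}-2-methyloxiran-2-yl]-5-methylidene-6-oxooct-1-en-3-yl acetate | C=C[C@@H](OC(C)=O)CC(=C)C(=O)CC[C@@]1(C)O[C@H]1COCc2ccc(OC)cc2 | intermediate
13 | (3S,6S)-6-hydroxy-8-[(2R,3S)-3-{[(4-methoxybenzyl)oxy]methyl}-2-methyloxiran-2-yl]-5-methylideneoct-1-en-3-yl acetate | C=C[C@@H](OC(C)=O)CC(=C)[C@@H](O)CC[C@@]1(C)O[C@H]1COCc2ccc(OC)cc2 | intermediate
14 | (3S,6S)-8-[(2R,3S)-3-{[(4-methoxybenzyl)oxy]methyl}-2-methyloxiran-2-yl]-5-methylidene-6-[(triethylsilyl)oxy]oct-1-en-3-yl acetate | C=C[C@@H](OC(C)=O)CC(=C)[C@@H](O[Si](CC)(CC)CC)CC[C@@]1(C)O[C@H]1COCc2ccc(OC)cc2 | intermediate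
15 | (3S,6S)-8-[(2R,3S)-3-{[(4-methoxybenzyl)oxy]methyl}-2-methyloxiran-2-yl]-5-methylidene-6-[(triethylsilyl)oxy]oct-1-en-3-ol | C=C[C@@H](O)CC(=C)[C@@H](O[Si](CC)(CC)CC)CC[C@@]1(C)O[C@H]1COCc2ccc(OC)cc2 | intermediate
16 | 2-(bromomethyl)prop-2-enoic acid | C=C(CBr)C(=O)O | starting material
17 | (3S,6S)-8-[(2R,3S)-3-{[(4-methoxybenzyl)oxy]methyl}-2-methyloxiran-2-yl]-5-methylidene-6-[(triethylsilyl)oxy]oct-1-en-3-yl 2-(bromomethyl)prop-2-enoate | C=C[C@@H](OC(=O)C(=C)CBr)CC(=C)[C@@H](O[Si](CC)(CC)CC)CC[C@@]1(C)O[C@H]1COCc2ccc(OC)cc2 | intermediate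
18 | (5S)-3-(bromomethyl)-5-{(3S)-5-[(2R,3S)-3-{[(4-methoxybenzyl)oxy]methyl}-2-methyloxiran-2-yl]-2-methylidene-3-[(triethylsilyl)oxy]pentyl}furan-2(5H)-one | BrCC1=C[C@H](CC(=C)[C@@H](O[Si](CC)(CC)CC)CC[C@@]2(C)O[C@H]2COCc3ccc(OC)cc3)OC1=O | intermediate
19 | (5S)-3-(bromomethyl)-5-{(3S)-5-[(2R,3S)-3-(hydroxymethyl)-2-methyloxiran-2-yl]-2-methylidene-3-[(triethylsilyl)oxy]pentyl}furan-2(5H)-one | BrCC1=C[C@H](CC(=C)[C@@H](O[Si](CC)(CC)CC)CC[C@@]2(C)O[C@H]2CO)OC1=O | intermediate
20 | (2R,3R)-3-{(3S)-5-[(2S)-4-(bromomethyl)-5-oxo-2,5-dihydrofuran-2-yl]-4-methylidene-3-[(triethylsilyl)oxy]pentyl}-3-methyloxirane-2-carbaldehyde | BrCC1=C[C@H](CC(=C)[C@@H](O[Si](CC)(CC)CC)CC[C@@]2(C)O[C@H]2C=O)OC1=O | intermediate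
21 | allylchromium dichloride derived from 20, ({(5S)-5-[(3S)-5-[(2R,3R)-3-formyl-2-methyloxiran-2-yl]-2-methylidene-3-[(triethylsilyl)oxy]pentyl]-2-oxo-2,5-dihydrofuran-3-yl}methyl)chromium dichloride | Cl[Cr](Cl)CC1=C[C@H](CC(=C)[C@@H](O[Si](CC)(CC)CC)CC[C@@]2(C)O[C@H]2C=O)OC1=O | intermediate (not isolated)
22 | (1S,4R,5S,6S,7S,8S)-4,5-epoxy-6-hydroxy-1-[(triethylsilyl)oxy]germacra-10(14),11(13)-dien-12,8-olide | C=C1C(=O)O[C@H]2CC(=C)[C@@H](O[Si](CC)(CC)CC)CC[C@@]3(C)O[C@H]3[C@@H](O)[C@H]12 | intermediate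
23 | angelic acid, (2Z)-2-methylbut-2-enoic acid | C/C=C(/C)C(=O)O | starting material
24 | (2Z)-2-methylbut-2-enoic 2,4,6-trichlorobenzoic anhydride | C/C=C(/C)C(=O)OC(=O)c1c(Cl)cc(Cl)cc1Cl | intermediate (not isolated)
25 | (1S,4R,5S,6S,7R,8S)-6-(angeloyloxy)-4,5-epoxy-1-[(triethylsilyl)oxy]germacra-10(14),11(13)-dien-12,8-olide | C=C1C(=O)O[C@H]2CC(=C)[C@@H](O[Si](CC)(CC)CC)CC[C@@]3(C)O[C@H]3[C@@H](OC(=O)/C(C)=C\C)[C@H]12 | intermediate
26 | (1S,4R,5S,6S,7R,8S)-6-(angeloyloxy)-4,5-epoxy-1-hydroxygermacra-10(14),11(13)-dien-12,8-olide (CNP0104965.1) | C=C1C(=O)O[C@H]2CC(=C)[C@@H](O)CC[C@@]3(C)O[C@H]3[C@@H](OC(=O)/C(C)=C\C)[C@H]12 | target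

**Step count**

Total: 18 steps. Longest linear sequence: 15 steps (nerol to target, steps 1–3 and 7–18); steps 4–6 make the second piece.

**Steps most likely to fail, with fallbacks**

Step 16 (ring closure). What may go wrong: addition on the butenolide face syn to the C8 side chain (cis-fused lactone), electron transfer from divalent chromium to the epoxy aldehyde (pinacol coupling or reductive oxirane opening), or intermolecular coupling. The fallback keeps the same C6–C7 closure but replaces the reductive organochromium by a thermal intramolecular allylboration free of metal salts. It sets out from 18: borylation with B2pin2 (Pd2(dba)3 cat., DMSO, 50 °C) should give the allyl pinacolboronate analogue of 18 F1. DDQ as in step 14 should give the epoxy alcohol analogue of 19 F2, and Dess–Martin oxidation the epoxy aldehyde analogue of 20 F3, which should be stable at room temperature because 2-acyl-substituted allylboronates add slowly. Heating F3 in toluene (2 mM, 90 °C) should close the ring through the compact boron chair transition state to the O-pinacolboryl derivative of 22 F4, and triethanolamine work-up comes back to the route at 22.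

Step 13 (metathesis). What may go wrong: loss of the allylic bromide to nucleophiles or to the metal alkylidene, and stalling of ring closure onto the hindered, electron-poor 1,1-disubstituted alkene with oligomer formation. The fallback introduces bromine only after the metathesis and sets out from 15. Commercial ethyl 2-(hydroxymethyl)acrylate is protected (4-methoxybenzyl trichloroacetimidate, cat. camphorsulfonic acid) to ethyl 2-{[(4-methoxybenzyl)oxy]methyl}prop-2-enoate F5 and saponified (LiOH) to 2-{[(4-methoxybenzyl)oxy]methyl}prop-2-enoic acid F6. Steglich esterification of 15 with F6 should give the 2-{[(4-methoxybenzyl)oxy]methyl}acrylate of 15 F7, and ring-closing metathesis (same catalyst, toluene, 80 °C) the 3-{[(4-methoxybenzyl)oxy]methyl} analogue of 18 F8. DDQ (2.5 equiv) should remove both PMB groups to the diol (5S)-3-(hydroxymethyl)-5-{(3S)-5-[(2R,3S)-3-(hydroxymethyl)-2-methyloxiran-2-yl]-2-methylidene-3-[(triethylsilyl)oxy]pentyl}furan-2(5H)-one F9. Corey–Kim bromination (N-bromosuccinimide, Me2S, CH2Cl2, −20 °C), which converts allylic but not saturated primary alcohols, comes back to the route at 19.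

Step 17 (angeloylation). What may go wrong: Z to E isomerization of the acyl group, slow acylation of the hindered C6 hydroxyl between the oxirane and C7, and at 80 °C base-induced translactonization to the 12,6-olide or migration of the C11=C13 alkene into the ring. The fallback builds the Z-alkene on the ester instead of transferring it and sets out from 22. Steglich esterification with 2-[bis(2,2,2-trifluoroethoxy)phosphoryl]propanoic acid F10 (from its commercial ethyl ester by LiOH saponification) should give the 6-O-{2-[bis(2,2,2-trifluoroethoxy)phosphoryl]propanoyl} derivative of 22 F11. Still–Gennari olefination with acetaldehyde (KN(SiMe3)2, 18-crown-6, THF, −78 °C) should give the (Z)-2-methylbut-2-enoate directly and comes back to the route at 25.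

**Further compounds**

F1 | step 16 | (5S)-5-{(3S)-5-[(2R,3S)-3-{[(4-methoxybenzyl)oxy]methyl}-2-methyloxiran-2-yl]-2-methylidene-3-[(triethylsilyl)oxy]pentyl}-3-[(4,4,5,5-tetramethyl-1,3,2-dioxaborolan-2-yl)methyl]furan-2(5H)-one | CC1(C)OB(CC2=C[C@H](CC(=C)[C@@H](O[Si](CC)(CC)CC)CC[C@@]3(C)O[C@H]3COCc4ccc(OC)cc4)OC2=O)OC1(C)C
F2 | step 16 | (5S)-5-{(3S)-5-[(2R,3S)-3-(hydroxymethyl)-2-methyloxiran-2-yl]-2-methylidene-3-[(triethylsilyl)oxy]pentyl}-3-[(4,4,5,5-tetramethyl-1,3,2-dioxaborolan-2-yl)methyl]furan-2(5H)-one | CC1(C)OB(CC2=C[C@H](CC(=C)[C@@H](O[Si](CC)(CC)CC)CC[C@@]3(C)O[C@H]3CO)OC2=O)OC1(C)C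
F3 | step 16 | (2R,3R)-3-methyl-3-{(3S)-4-methylidene-5-[(2S)-5-oxo-4-[(4,4,5,5-tetramethyl-1,3,2-dioxaborolan-2-yl)methyl]-2,5-dihydrofuran-2-yl]-3-[(triethylsilyl)oxy]pentyl}oxirane-2-carbaldehyde | CC1(C)OB(CC2=C[C@H](CC(=C)[C@@H](O[Si](CC)(CC)CC)CC[C@@]3(C)O[C@H]3C=O)OC2=O)OC1(C)C
F4 | step 16 | 6-O-(4,4,5,5-tetramethyl-1,3,2-dioxaborolan-2-yl) derivative of 22 | C=C1C(=O)O[C@H]2CC(=C)[C@@H](O[Si](CC)(CC)CC)CC[C@@]3(C)O[C@H]3[C@@H](OB4OC(C)(C)C(C)(C)O4)[C@H]12
F5 | step 13 | ethyl 2-{[(4-methoxybenzyl)oxy]methyl}prop-2-enoate | C=C(COCc1ccc(OC)cc1)C(=O)OCC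
F6 | step 13 | 2-{[(4-methoxybenzyl)oxy]methyl}prop-2-enoic acid | C=C(COCc1ccc(OC)cc1)C(=O)O
F7 | step 13 | (3S,6S)-8-[(2R,3S)-3-{[(4-methoxybenzyl)oxy]methyl}-2-methyloxiran-2-yl]-5-methylidene-6-[(triethylsilyl)oxy]oct-1-en-3-yl 2-{[(4-methoxybenzyl)oxy]methyl}prop-2-enoate | C=C[C@@H](OC(=O)C(=C)COCc1ccc(OC)cc1)CC(=C)[C@@H](O[Si](CC)(CC)CC)CC[C@@]2(C)O[C@H]2COCc3ccc(OC)cc3
F8 | step 13 | (5S)-3-{[(4-methoxybenzyl)oxy]methyl}-5-{(3S)-5-[(2R,3S)-3-{[(4-methoxybenzyl)oxy]methyl}-2-methyloxiran-2-yl]-2-methylidene-3-[(triethylsilyl)oxy]pentyl}furan-2(5H)-one | COc1ccc(COCC2=C[C@H](CC(=C)[C@@H](O[Si](CC)(CC)CC)CC[C@@]3(C)O[C@H]3COCc4ccc(OC)cc4)OC2=O)cc1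
F9 | step 13 | (5S)-3-(hydroxymethyl)-5-{(3S)-5-[(2R,3S)-3-(hydroxymethyl)-2-methyloxiran-2-yl]-2-methylidene-3-[(triethylsilyl)oxy]pentyl}furan-2(5H)-one | OCC1=C[C@H](CC(=C)[C@@H](O[Si](CC)(CC)CC)CC[C@@]2(C)O[C@H]2CO)OC1=O
F10 | step 17 | 2-[bis(2,2,2-trifluoroethoxy)phosphoryl]propanoic acid | CC(C(=O)O)P(=O)(OCC(F)(F)F)OCC(F)(F)F
F11 | step 17 | 6-O-{2-[bis(2,2,2-trifluoroethoxy)phosphoryl]propanoyl} derivative of 22 | C=C1C(=O)O[C@H]2CC(=C)[C@@H](O[Si](CC)(CC)CC)CC[C@@]3(C)O[C@H]3[C@@H](OC(=O)C(C)P(=O)(OCC(F)(F)F)OCC(F)(F)F)[C@H]12
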